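**Retrosynthetic overview**
1. Feature: the ring C1–C6, the ester carbon on C1 and its OMe are the intact skeleton of methyl benzoate (1), and the C3 carbinol of the target lies meta to C1, where an arene dioxygenase places oxygen. Hence 1 ⇒ cis-diene diol 2 (O3 kept, O2 sacrificial).
2. O4/O5: acetonide 3 → bromohydrin 4 → α-oxirane 5 (syn to the diol oxygens), opened at allylic C5 with inversion by (E)-3-methylpent-2-enoic acid (6) to give 7 (C5 ester β, C4 OH α).
3. Differentiation: O4 silylated (8), ketal removed (9), O2 and O3 esterified with 6 (10); the O2 ester is only a leaving group.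
4. Alkene relocation: hydride to C6 of the C1=C6 enoate gives enolate 11, which expels the O2 carboxylate to give the C1=C2 enoate 12; desilylation gives target 13.
5. Ring order: no ring is closed; the only carbocycle is the arene ring of 1, dearomatised in step 1.

Key step: step 1

Remark: ring atoms are numbered as in the target throughout (C1 bears CO2Me, C2 is vinylic in the target, C6 is its CH2); α is the ring face carrying the two enzyme-delivered oxygens, β the opposite face. Compounds 1 and 6 are taken as purchased.

**Step 1**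
Reactants: 1 methyl benzoate
Product: 2 methyl (5S,6R)-5,6-dihydroxycyclohexa-1,3-diene-1-carboxylate
Conditions: E. coli JM109(pDTG601A) whole cells expressing toluene dioxygenase (IPTG-induced), air/O2, glucose feed, mineral medium pH 7, 30–35 °C, slow feed of 1; EtOAc extraction
Reagents that add atoms: dioxygen, O=O
Why: The Rieske-type non-heme iron dioxygenase binds 1 next to its mononuclear iron site, reduces O2 there with two electrons supplied by NADH, and transfers both oxygen atoms to one face of the arene C2–C3 bond, so that two C–O bonds form suprafacially and the ring is dearomatised without any ring being closed. The closest known reaction type is the whole-cell toluene dioxygenase cis-dihydroxylation of monosubstituted benzenes (halobenzenes, toluene, benzoate esters). Both new stereocentres (C5 S and C6 R of 2) are set by the protein alone, which holds the ring by its substituent and thereby fixes which pair of carbons and which enantioface meet the iron-bound oxidant. The step needs regioselection for the ortho,meta bond over the ipso,ortho bond and a single absolute configuration, and both follow from the seating of the CO2Me group in the substituent pocket of the active site. The meta carbinol carbon is C3 of the target and already has its configuration, the ortho oxygen serves later as the leaving group, and the electron-poor ester slows the acid-catalysed dehydration of 2 back to an arene.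

**Step 2**
Reactants: 2 methyl (5S,6R)-5,6-dihydroxycyclohexa-1,3-diene-1-carboxylate
Product: 3 methyl (3aR,7aS)-2,2-dimethyl-3a,7a-dihydro-1,3-benzodioxole-4-carboxylate
Conditions: 2,2-dimethoxypropane, TsOH·H2O (cat.), acetone, 0 °C to rt
Reagents that add atoms: 2,2-dimethoxypropane, COC(C)(C)OC
Why: Acid-catalysed transketalisation of the cis-1,2-diol should give the cis-fused dioxolane without touching a stereocentre; the ketal masks O2/O3, stops rearomatisation and shields the α face.

**Step 3**
Reactants: 3 methyl (3aR,7aS)-2,2-dimethyl-3a,7a-dihydro-1,3-benzodioxole-4-carboxylate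
Product: 4 methyl (3aR,6S,7R,7aR)-7-bromo-6-hydroxy-2,2-dimethyl-3a,6,7,7a-tetrahydro-1,3-benzodioxole-4-carboxylate (Br at C4 β, OH at C5 α)
Conditions: NBS (1.1 equiv), DME/H2O (3:2), 0 °C, dark
Reagents that add atoms: N-bromosuccinimide, O=C1CCC(=O)N1Br; water, O
Why: Bromohydrin formation: Br+ should add to the electron-richer distal C4=C5 alkene from the β face (anti to the dioxolane) and water should open the bromonium ion at allylic C5 from the α face (anti addition), which sets C4 and C5; either regiochemistry of a trans bromohydrin would lead to the same oxirane in step 4.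

**Step 4**
Reactants: 4 bromohydrin (Br at C4 β, OH at C5 α)
Product: 5 methyl (3aR,6S,7S,7aR)-6,7-epoxy-2,2-dimethyl-3a,6,7,7a-tetrahydro-1,3-benzodioxole-4-carboxylate (C4–C5 oxirane on the α face, syn to the dioxolane)
Conditions: NaH (1.1 equiv), THF, 0 °C
Reagents that add atoms: none
Why: Intramolecular Williamson etherification (SN2): the C5 alkoxide displaces the anti bromide at C4 with inversion, so the oxirane oxygen should lie on the α face; a non-nucleophilic base avoids conjugate addition to the enoate.

**Step 5**
Reactants: 5 syn-epoxy acetonide; 6 (E)-3-methylpent-2-enoic acid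
Product: 7 methyl (3aR,6R,7S,7aS)-7-hydroxy-2,2-dimethyl-6-{[(2E)-3-methylpent-2-enoyl]oxy}-3a,6,7,7a-tetrahydro-1,3-benzodioxole-4-carboxylate (C5 ester β, C4 OH α)
Conditions: 6 (3 equiv), i-Pr2NEt (0.5 equiv), MeCN, 60 °C
Reagents that add atoms: (E)-3-methylpent-2-enoic acid, CC/C(C)=C/C(=O)O
Why: SN2 opening of a vinyl oxirane by a carboxylate: attack should occur at allylic C5 (activated by the adjacent π system, whereas C4 is deactivated by the β-oxygen at C3) from the β face with inversion, which sets C5 and leaves the oxirane oxygen as the α-hydroxyl at C4; the excess acid protonates the alkoxide at once and limits O5→O4 acyl migration.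

**Step 6**
Reactants: 7 C4-hydroxy C5-ester acetonide
Product: 8 methyl (3aR,6R,7S,7aR)-7-[(tert-butyldimethylsilyl)oxy]-2,2-dimethyl-6-{[(2E)-3-methylpent-2-enoyl]oxy}-3a,6,7,7a-tetrahydro-1,3-benzodioxole-4-carboxylate
Conditions: TBSOTf (1.3 equiv), 2,6-lutidine (2 equiv), CH2Cl2, −78 to 0 °C
Reagents that add atoms: tert-butyldimethylsilyl triflate, CC(C)(C)[Si](C)(C)OS(=O)(=O)C(F)(F)F
Why: Silylation of a hindered secondary alcohol with a silyl triflate and a non-nucleophilic base, which marks O4 as the one oxygen that is not to be acylated and does not promote acyl migration.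

**Step 7**
Reactants: 8 C4 silyl ether acetonide
Product: 9 methyl (3R,4R,5R,6R)-4-[(tert-butyldimethylsilyl)oxy]-5,6-dihydroxy-3-{[(2E)-3-methylpent-2-enoyl]oxy}cyclohex-1-ene-1-carboxylate (target numbering: O2 and O3 free, O4 silylated, O5 acylated)
Conditions: AcOH/H2O (4:1), 40 °C
Reagents that add atoms: none
Why: Acid-catalysed ketal hydrolysis through a tertiary oxocarbenium ion, which should be much faster in this weak acid than solvolysis of the hindered secondary silyl ether or of the esters; no stereocentre is touched.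

**Step 8**
Reactants: 9 C2,C3-diol; 6 (E)-3-methylpent-2-enoic acid
Product: 10 methyl (3R,4S,5R,6R)-4-[(tert-butyldimethylsilyl)oxy]-3,5,6-tris{[(2E)-3-methylpent-2-enoyl]oxy}cyclohex-1-ene-1-carboxylate (target numbering: esters at O2, O3, O5)
Conditions: 6 (4 equiv), DCC (4 equiv), DMAP (0.5 equiv), CH2Cl2, 0 °C to rt
Reagents that add atoms: (E)-3-methylpent-2-enoic acid, CC/C(C)=C/C(=O)O
Why: Steglich esterification of both secondary hydroxyls under near-neutral conditions that should keep the (E)-enoyl geometry; the O3 ester is the one kept in the target and the O2 ester is installed as the nucleofuge for step 9.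

**Step 9**
Reactants: 10 silylated triester
Product: 12 methyl (3R,4S,5R)-4-[(tert-butyldimethylsilyl)oxy]-3,5-bis{[(2E)-3-methylpent-2-enoyl]oxy}cyclohex-1-ene-1-carboxylate, via copper ester enolate 11 (not isolated)
Conditions: [(Ph3P)CuH]6 (0.2 equiv of hexamer, 1.2 equiv of hydride), degassed PhMe, 0 °C to rt; aq. NH4Cl
Reagents that add atoms: none
Why: Conjugate reduction with β-elimination (the SN2′ reduction known for Morita–Baylis–Hillman-type allylic esters): the monovalent copper hydride should deliver hydride to C6 of the ring enoate to give enolate 11, which expels the C2 carboxylate by E1cB so that the alkene moves to C1=C2 and C6 becomes CH2 without a new stereocentre; the ring enoate has a β-CH and two allylic C–O bonds, whereas the side-chain enoates are β,β-dialkyl and should react far more slowly with the bulky cluster, and hydride is kept near one equivalent to spare 12.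

**Step 10**
Reactants: 12 4-O-silylated target
Product: 13 methyl (3R,4S,5R)-4-hydroxy-3,5-bis{[(2E)-3-methylpent-2-enoyl]oxy}cyclohex-1-ene-1-carboxylate (target, CNP0268575.1)
Conditions: HF·pyridine, pyridine/THF, 0 °C to rt
Reagents that add atoms: none
Why: Fluoride-mediated Si–O cleavage under mildly acidic conditions, which avoids a free alkoxide at O4 and so should prevent acyl migration from O3 or O5; no stereocentre is touched.

**Compound list**
1 | methyl benzoate | COC(=O)c1ccccc1 | starting material
2 | methyl (5S,6R)-5,6-dihydroxycyclohexa-1,3-diene-1-carboxylate | O[C@@H]1[C@H](O)C(C(=O)OC)=CC=C1 | intermediate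
3 | methyl (3aR,7aS)-2,2-dimethyl-3a,7a-dihydro-1,3-benzodioxole-4-carboxylate | CC2(C)O[C@@H]1[C@H](O2)C(C(=O)OC)=CC=C1 | intermediate
4 | methyl (3aR,6S,7R,7aR)-7-bromo-6-hydroxy-2,2-dimethyl-3a,6,7,7a-tetrahydro-1,3-benzodioxole-4-carboxylate | CC2(C)O[C@@H]1[C@H](O2)C(C(=O)OC)=C[C@H](O)[C@H]1Br | intermediate
5 | methyl (3aR,6S,7S,7aR)-6,7-epoxy-2,2-dimethyl-3a,6,7,7a-tetrahydro-1,3-benzodioxole-4-carboxylate (oxirane syn to dioxolane) | CC2(C)O[C@@H]1[C@H](O2)C(C(=O)OC)=C[C@@H]3O[C@H]13 | intermediate
6 | (E)-3-methylpent-2-enoic acid | CC/C(C)=C/C(=O)O | starting material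
7 | methyl (3aR,6R,7S,7aS)-7-hydroxy-2,2-dimethyl-6-{[(2E)-3-methylpent-2-enoyl]oxy}-3a,6,7,7a-tetrahydro-1,3-benzodioxole-4-carboxylate | CC2(C)O[C@@H]1[C@H](O2)C(C(=O)OC)=C[C@@H](OC(=O)/C=C(\C)CC)[C@@H]1O | intermediate
8 | methyl (3aR,6R,7S,7aR)-7-[(tert-butyldimethylsilyl)oxy]-2,2-dimethyl-6-{[(2E)-3-methylpent-2-enoyl]oxy}-3a,6,7,7a-tetrahydro-1,3-benzodioxole-4-carboxylate | CC2(C)O[C@@H]1[C@H](O2)C(C(=O)OC)=C[C@@H](OC(=O)/C=C(\C)CC)[C@@H]1O[Si](C)(C)C(C)(C)C | intermediate
9 | methyl (3R,4R,5R,6R)-4-[(tert-butyldimethylsilyl)oxy]-5,6-dihydroxy-3-{[(2E)-3-methylpent-2-enoyl]oxy}cyclohex-1-ene-1-carboxylate | O[C@@H]1[C@H](O)C(C(=O)OC)=C[C@@H](OC(=O)/C=C(\C)CC)[C@@H]1O[Si](C)(C)C(C)(C)C | intermediate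
10 | methyl (3R,4S,5R,6R)-4-[(tert-butyldimethylsilyl)oxy]-3,5,6-tris{[(2E)-3-methylpent-2-enoyl]oxy}cyclohex-1-ene-1-carboxylate | CC/C(C)=C/C(=O)O[C@@H]1[C@H](OC(=O)/C=C(\C)CC)C(C(=O)OC)=C[C@@H](OC(=O)/C=C(\C)CC)[C@@H]1O[Si](C)(C)C(C)(C)C | intermediate
11 | triphenylphosphine-ligated copper ester enolate formed from 10 by hydride addition at C6 (enolate geometry not defined) | CC/C(C)=C/C(=O)O[C@@H]1[C@H](OC(=O)/C=C(\C)CC)C(=C(OC)O[Cu])C[C@@H](OC(=O)/C=C(\C)CC)[C@@H]1O[Si](C)(C)C(C)(C)C | intermediate
12 | methyl (3R,4S,5R)-4-[(tert-butyldimethylsilyl)oxy]-3,5-bis{[(2E)-3-methylpent-2-enoyl]oxy}cyclohex-1-ene-1-carboxylate | CC/C(C)=C/C(=O)O[C@@H]1C=C(C(=O)OC)C[C@@H](OC(=O)/C=C(\C)CC)[C@@H]1O[Si](C)(C)C(C)(C)C | intermediate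
13 | methyl (3R,4S,5R)-4-hydroxy-3,5-bis{[(2E)-3-methylpent-2-enoyl]oxy}cyclohex-1-ene-1-carboxylate (methyl 3,5-di-O-acylshikimate) | CC/C(C)=C/C(=O)O[C@@H]1C=C(C(=O)OC)C[C@@H](OC(=O)/C=C(\C)CC)[C@@H]1O | target

**Step count and risks**
Total steps: 10. Longest linear sequence: 10 steps (1 → 13); acid 6 enters in steps 5 and 8.

Steps most likely to fail:

1. Step 9. The copper hydride may add to the side-chain enoates or to the new C1=C2 enoate of 12 at a rate close to that of the wanted addition, or may be too hindered to reach C6, so that over-reduced or unchanged material results. The fallback sets out from 5 and comes back at 12; it moves the alkene before any side-chain alkene is present and uses hydrogenation followed by base elimination instead of a hydride reagent. Acetic acid (i-Pr2NEt cat., MeCN, 60 °C) should open 5 to the hydroxy acetate F1, and TBSOTf/2,6-lutidine should give the silyl ether F2. AcOH/H2O should then give the diol F3, and Ac2O/pyridine/DMAP the triacetate F4. H2 over Rh/Al2O3 in EtOH should saturate the ring enoate to the saturated triacetate F5 (C1 epimers, of no consequence). DBU in CH2Cl2 should then eliminate the C2 acetate by E1cB to give methyl 3,5-di-O-acetyl-4-O-(tert-butyldimethylsilyl)shikimate F6. K2CO3/MeOH at 0 °C should remove both acetates to give methyl 4-O-(tert-butyldimethylsilyl)shikimate F7, which is esterified at O3 and O5 with 6 (DCC, DMAP, CH2Cl2) to 12.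

2. Step 5. The carboxylate is a weak nucleophile, so opening may be slow, and in the warm buffered medium the acyl group may migrate from O5 to O4 or the enoate may degrade before conversion is complete. The fallback sets out from 5 and comes back at 7; it separates C–O bond formation from acylation. Hydrolytic opening at allylic C5 (H2O/MeCN, PhCO2Na cat., 70 °C) should give the trans-diol F8 (C4 OH α, C5 OH β). The allylic, less hindered C5 hydroxyl is then esterified selectively with 6 (1.05 equiv, DCC, DMAP cat., CH2Cl2, −20 °C) to give 7.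

3. Step 7. Solvolysis or O4→O3 migration of the silyl ether may compete with ketal hydrolysis in aqueous acid. The fallback sets out from 2 and comes back at 10; it uses no ketal, the oxirane itself masking O4 while O2 and O3 are acylated. Buffered mCPBA (NaHCO3, CH2Cl2, 0 °C) should epoxidise the distal alkene of the free diol on the hydroxyl face by hydrogen-bond delivery to give the epoxy diol F9. Esterification with 6 (DCC, DMAP, CH2Cl2, 0 °C) should give the epoxy diester F10, and opening with 6 under the conditions of step 5 the hydroxy triester F11. TBSOTf/2,6-lutidine then gives 10.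

**Further compounds**
F1 | step 9 | hydroxy acetate (7 with acetyl in place of the 3-methylpent-2-enoyl group) | CC2(C)O[C@@H]1[C@H](O2)C(C(=O)OC)=C[C@@H](OC(C)=O)[C@@H]1O
F2 | step 9 | silyl ether (8 with acetyl in place of the 3-methylpent-2-enoyl group) | CC2(C)O[C@@H]1[C@H](O2)C(C(=O)OC)=C[C@@H](OC(C)=O)[C@@H]1O[Si](C)(C)C(C)(C)C
F3 | step 9 | diol (9 with acetyl in place of the 3-methylpent-2-enoyl group) | O[C@@H]1[C@H](O)C(C(=O)OC)=C[C@@H](OC(C)=O)[C@@H]1O[Si](C)(C)C(C)(C)C
F4 | step 9 | triacetate (10 with three acetyl groups) | CC(=O)O[C@@H]1[C@H](OC(C)=O)C(C(=O)OC)=C[C@@H](OC(C)=O)[C@@H]1O[Si](C)(C)C(C)(C)C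
F5 | step 9 | saturated triacetate (F4 with C1=C6 hydrogenated, C1 epimers) | CC(=O)O[C@@H]1[C@H](OC(C)=O)C(C(=O)OC)C[C@@H](OC(C)=O)[C@@H]1O[Si](C)(C)C(C)(C)C
F6 | step 9 | methyl 3,5-di-O-acetyl-4-O-(tert-butyldimethylsilyl)shikimate | CC(=O)O[C@@H]1C=C(C(=O)OC)C[C@@H](OC(C)=O)[C@@H]1O[Si](C)(C)C(C)(C)C
F7 | step 9 | methyl 4-O-(tert-butyldimethylsilyl)shikimate | O[C@@H]1C=C(C(=O)OC)C[C@@H](O)[C@@H]1O[Si](C)(C)C(C)(C)C
F8 | step 5 | trans-diol (7 without the acyl group; C4 OH α, C5 OH β) | CC2(C)O[C@@H]1[C@H](O2)C(C(=O)OC)=C[C@@H](O)[C@@H]1O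
F9 | step 7 | epoxy diol (5 without the isopropylidene group) | O[C@@H]1[C@H](O)C(C(=O)OC)=C[C@@H]3O[C@H]13
F10 | step 7 | epoxy diester (O2 and O3 esters of F9 with 6) | CC/C(C)=C/C(=O)O[C@@H]1[C@H](OC(=O)/C=C(\C)CC)C(C(=O)OC)=C[C@@H]3O[C@H]13
F11 | step 7 | hydroxy triester (10 without the silyl group) | CC/C(C)=C/C(=O)O[C@@H]1[C@H](OC(=O)/C=C(\C)CC)C(C(=O)OC)=C[C@@H](OC(=O)/C=C(\C)CC)[C@@H]1O
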